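The readings were computed with made-up constants, and the scatter is random.

A chemist who holds one earlier run, the birch run, wants to foresee the flask with equal charges.

- birch: first end groups 0.25 M; second end groups 0.12 M; run made earlier
- flask: first end groups 0.25 M; second end groups 0.250 M; time 80 min

birch run (percent of the first end groups charged)

| time / min | links / % | first end groups / % |
|---|---|---|
| 0.417 | 25 | 74 |
| 1.33 | 39 | 57 |
| 2.50 | 45 | 59 |
| 3.00 | 44 | 58 |
| 5.00 | 40 | 58 |
| 6.00 | 42 | 54 |
| 8.00 | 44 | 51 |

(scatter of a reading: 2 percentage points)

- each molecule carries two end groups: a chain counts once for every two ends that are left, dead ends included; the units are half of the end groups of the two monomers charged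
- a link that another step uses up counts as cut, two dead ends; so do two ends of one kind that react with each other

1. average number of monomer units in a chain (unreacted monomers counted as chains of one) at 80 min
2. part of the first end groups that has reacted at 80 min

In the birch run second end groups are the limiting reagent, 0.12 M against 0.25 M of first end groups, yet from 2.50 min on the links average 43.0%, or 0.107 M. Suppose, then, that second end groups also decay in a first-order step, while linking needs a first end group too. The concentration of first end groups then sets the split, and summing over the run, second ends lost = m × ln(first ends charged / first ends left). You get 0.0222 M: the split concentration, the amount of first end groups at which a second end group is as likely to decay as to link.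

With equal charges, the free first ends x equal the second ends lost, so x = m × ln(charge / x), and dp is charge / x. Start at m and average each value with what the formula returns: 0.0380 M, then 0.0400 M. I commit to dp 6.26 and c 84.0%.

The weak link is m, which rests on a small difference. Lowering the mean links by its scatter, 0.89 percentage points, gives 0.0270 M, and the same averaging from x then gives 0.0447 M, 0.0456 M, so dp may fall to 5.49.

The forecast, reading the stall as “a reversible link”, gave dp 3.8 and c 81%, a lower dp than mine. The flask gives dp 5.47 and c 84.4%.

    first end groups + second end groups → links + by-product (k = 0.180 L mol⁻¹ s⁻¹)
    2 first end groups → self-condensation product (k = 3.50 × 10⁻⁴ L mol⁻¹ s⁻¹)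
    second end groups → decomposed reagent (k = 0.00480 s⁻¹)

In the flask, linking and decay ran together at first: by 8.00 min the second end groups stood at 0.0613% of their charge, links at 81.7%, and decomposed reagent at 0.0456 M, against 0.0377 M reckoned from m with those links. Up to 80 min links stayed at 81.7% while self-condensation product rose from 0.593% to 2.68%. For the neighbour flask charged with 0.062 M of second end groups, m gives links of 0.0557 M, or 22.3%, and dp 1.55; that neighbour holds 22.1% links and dp 1.55.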